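Assumption: the configuration encoded in the structure is taken as absolute, (4S,5R,7R,8R,9S,10S) in eremophilane numbering. Eremophilane locants are used for all decalins and, by extension, for their bicyclic precursors; ring B is C10–C1–C2–C3–C4–C5, ring A is C5–C10, and β is the decalin face that carries both methyl groups and H10.

## Analysis of the target

Target 30 is a 2-oxoeremophil-11-ene, a cis-fused decalin. Ring B carries the C2 ketone, the secondary methyl group at C4 and the angular methyl group at C5. Ring A carries the isopropenyl group at C7, the acetate at C8 and the tiglate at C9.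

The six stereocentres form two contiguous triads. In C4/C5/C10 both methyl groups and H10 are β. In C7/C8/C9 the isopropenyl group is β and both acyloxy groups are α, so the two esters are cis to each other, O8 is trans to isopropenyl and O9 is trans to H10.

In the ring A chair that keeps isopropenyl and acetate equatorial, the C9 tiglate is axial and syn-axial to the C5–C4 bond. It therefore sits on the concave face, under ring B.

The sensitive points are:
- the isopropenyl alkene, which moves into conjugation with any C8 carbonyl;
- two different esters on a cis-diol, which invites acyl migration;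
- C7 and C10, which become epimerisable whenever C8 or C9 is a ketone.

The C2 ketone has no α-stereocentre and can be masked and released freely.

The hard parts are the quaternary C5 flanked by two tertiary centres in a cis-fused ring, and the concave axial oxygen at C9.

The strategy rests on ring B. If C7 and C8 are traced back to a C6=C7 alkene with oxygen on C8, the chain C2(=O)–C3–C4–C5–C6=C7 is a δ,ε-unsaturated ketone. That is the retron of an oxy-Cope rearrangement in which C4–C5 is the bond made and C2–C7 the bond broken, so the precursor is a bicyclo[2.2.2]octenol.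

## Retrosynthetic reasoning

**C2 ketal and the two esters (30 ⇒ 29 ⇒ 28).** The ketone is released last because it must stay hidden from every hydride and enolate step and carries no stereochemical risk. The tigloyl C–O bond at C9 is cut next, because the 9α-hydroxyl only exists late in the route; the forward step must acylate a hindered axial alcohol beside an acetate.

**C9–H bond (28 ⇒ 27).** The 9α oxygen is on the concave face, where an electrophilic oxygen source will not go. A hydride approaching a C9 ketone from the open β face puts the oxygen exactly there. The cut gains a reagent-independent, conformationally dictated C9 configuration; the forward reduction must attack equatorially and must not disturb the C8 acetate.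

**Protecting-group and oxidation-level changes (27 ⇒ 26 ⇒ 25 ⇒ 24).** The C9 oxygen is first carried as its β epimer under a silyl ether. In this configuration it is equatorial and locks the ring A chair while C7 and C8 are set. The acetate is placed on O8 before the silyl group is removed, so the two oxygens are never free together.

**C8–H bond (24 ⇒ 23).** The C8 alcohol comes from the ketone by axial hydride delivery. The forward step must give the equatorial 8α alcohol, trans to both neighbours.

**C7–H and C7–C11 bonds (23 ⇒ 21 ⇒ 20 ⇒ 19).** The C6=C7–C8=O enone makes C7 the one carbon that can be iodinated and cross-coupled, so the three-carbon unit enters at a defined position. An enolate alkylation would be regiochemically ambiguous and would give an axial C–C bond. The forward conjugate reduction must protonate C7 to leave isopropenyl equatorial without moving its double bond.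

**C9–O bond (19 ⇒ 18 ⇒ 16).** Oxygen is introduced at the enone stage because 16, with C5 quaternary, can enolise only towards C9. After the isopropenyl group is in place, the doubly activated C7–H would compete.

**Functional-group adjustments (16 ⇒ 15 ⇒ 14 ⇒ 13 ⇒ 12).** The enone comes from the allylic benzyl ether by debenzylation and oxidation. The C2 ketone is ketalised. The two C1 methoxy groups, which are what remains of the quinone ketal, are removed reductively.

**Key disconnection (12 ⇒ 9).** Re-forming C2–C7 and cutting C4–C5 turns the cis-decalin into a bicyclo[2.2.2]octenol. This removes ring B, the quaternary centre and two stereocentres in one step. The forward [3,3] shift must go through the cage-enforced boat with the propenyl group syn to the alkene.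

**C2–C3 bond (9 ⇒ 5 + 8, 8 from 6 via 7).** The propenyl group is added to the ketone as a Z-configured organometallic. The forward addition must occur on the carbonyl face that looks at the alkene.

**C7–C8 and C9–C10 bonds (5 ⇒ 4 ⇒ 3 + 2, 3 ⇐ 1).** A Diels–Alder cut opens the bicycle to the masked o-benzoquinone 3 and enol ether 2. Diene 3 comes from phenol 1 by oxidative dearomatisation, and already holds the C5 methyl group, the C2 carbonyl and the C1 ketal. Both partners are achiral, so racemic 4 is resolved to 5 before any further material is invested.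

## Alternatives that were turned down

**Alternative 1: carbonyl-ene closure of ring A.**
- Disconnection: C7–C8. The precursor is the 7,8-seco aldehyde A2, a ring B cyclohexane with a prenyl chain on C5 and an α-silyloxy acetaldehyde unit on C10.
- Forward key step: an alkylaluminium chloride promotes the intramolecular ene reaction, giving alcohol A1 with the isopropenyl group and the C8 hydroxyl formed together.
- For: A1 is the same structure as 24 of the chosen route. The ene step makes isopropenyl and the trans-diequatorial C8 alcohol without ever passing through a C8 ketone, so the conjugation risk of steps 12–14 is absent. On the ring A endgame this alternative is stronger.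
- Against: A2 must already contain the full C4/C5/C10 triad, with a quaternary C5 bearing two different carbon chains, plus a C9 stereocentre α to an epimerisable aldehyde. The hardest part of the molecule is untouched by the key step and needs its own multistep stereocontrol. The C9 oxygen in A1 still has the β configuration and needs the same inversion.
- Comparison: the chosen route offers in exchange the whole ring B triad from one pericyclic step on a bicycle that is two steps from a phenol.

**Alternative 2: intramolecular Diels–Alder of a silyloxydiene with a tiglyl ketone.**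
- Disconnection: C3–C4 and C5–C10. The precursor is the open-chain trienone A4; cycloaddition gives the 6-oxo decalin silyl enol ether A3.
- For: both rings and C4, C5 and C10 form at once; the E alkene geometry maps onto the cis-dimethyl pair; the enol ether is the latent C2 ketone. The C7–C9 triad could come from a chiral-pool diol, so no resolution is needed. On absolute stereocontrol and convergency it is stronger.
- Against: the dienophile is an α-branched, trisubstituted enone alkene that must form a quaternary centre, which is electronically and sterically poor. The cis fusion depends on an endo/exo preference that nothing enforces. C7 in A4 lies between a ketone and an isopropenyl group and will epimerise or conjugate under thermal or Lewis acid activation. The C6 carbonyl of A3 is superfluous and must be removed next to C5 and C7. The acetonide leaves the two oxygens undifferentiated.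
- Comparison: in the chosen route the cage, not a transition-state preference, fixes the fusion and the methyl relationship.

**Alternative 3: desymmetrising amine-catalysed Michael closure of ring B.**
- Disconnection: C1–C10. The precursor is cyclohexadienone A6; the enamine of its methyl ketone adds to one enone arm to give dione A5.
- For: A5 is the free diketone of which 16 is the C2 ketal, and it would be reached in far fewer steps than the eight needed here, with catalytic absolute control and no resolution. On step economy to the enone stage it is clearly stronger.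
- Against: A6 needs a quaternary C5 carrying a methyl group and a branched chain whose C4 stereocentre is already set. Oxidative dearomatisation of a para-substituted phenol delivers a heteroatom, not carbon, to that position, so A6 is not readily made. Because C4 is already stereogenic, the two enone arms are diastereotopic, and the C4/C5 relationship depends on the catalyst overriding or matching the substrate. The two ketones of A5 then have to be told apart.
- Comparison: the chosen route fixes the cis-4,5-dimethyl relationship by alkene geometry through a rigid boat, at the cost of a resolution and a longer path.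

Key step: step 4

## Route

Step 1
Reactants: 1 2-methoxy-4-methylphenol; 2 benzyl vinyl ether
Product: 4 rac-7-endo-benzyloxy-3,3-dimethoxy-5-methylbicyclo[2.2.2]oct-5-en-2-one, via 6,6-dimethoxy-4-methylcyclohexa-2,4-dien-1-one 3 (not isolated)
Conditions: PhI(OAc)2 (1.1 equiv), 2 (10 equiv), MeOH, rt, 1 added over 6 h
Reagents that add atoms: methanol, CO
Why: Oxidative dearomatisation of the guaiacol by the trivalent iodine reagent in methanol gives masked o-benzoquinone 3, which is trapped as it forms in an inverse-electron-demand Diels–Alder reaction; slow addition keeps 3 dilute and suppresses its dimerisation. The nucleophilic CH2 of the enol ether bonds to the dienone terminus remote from the carbonyl and the alkoxy group lies endo, so the benzyloxy carbon (C8) ends on the carbonyl-side bridgehead (C7), syn to the new alkene.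

Step 2
Reactants: 4 rac-7-endo-benzyloxy-3,3-dimethoxy-5-methylbicyclo[2.2.2]oct-5-en-2-one
Product: 5 (1R,4R,7R)-7-benzyloxy-3,3-dimethoxy-5-methylbicyclo[2.2.2]oct-5-en-2-one
Conditions: preparative SFC, amylose tris(3,5-dimethylphenylcarbamate) phase, CO2/i-PrOH, 35 °C
Reagents that add atoms: none
Why: Resolution by chromatography on a chiral stationary phase; the ketone is rigid, carries an aryl group for recognition and cannot racemise because both α-carbons (bridgehead and ketal) are non-enolisable. The antipode to be kept would be assigned by crystallography of a derivative.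

Step 3
Reactants: 5 (1R,4R,7R)-7-benzyloxy-3,3-dimethoxy-5-methylbicyclo[2.2.2]oct-5-en-2-one; 6 (Z)-1-bromoprop-1-ene
Product: 9 (1R,2S,4R,7R)-7-benzyloxy-3,3-dimethoxy-5-methyl-2-[(Z)-prop-1-enyl]bicyclo[2.2.2]oct-5-en-2-ol, via (Z)-prop-1-enyllithium 7 (not isolated), via (Z)-prop-1-enylmagnesium bromide 8 (not isolated)
Conditions: 6, t-BuLi (2 equiv), Et2O, −78 °C; MgBr2·OEt2; then 5, THF, −78 to 0 °C; H2O
Reagents that add atoms: none
Why: Bromine–lithium exchange at −78 °C keeps the Z geometry, and Grignard 1,2-addition to the non-enolisable ketone follows. Attack comes from the carbonyl face that looks at the C5=C6 bridge, because the other face is screened by the C–H bonds of the saturated bridge; this places the propenyl group syn to the alkene, as the [3,3] shift requires.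

Step 4
Reactants: 9 (1R,2S,4R,7R)-7-benzyloxy-3,3-dimethoxy-5-methyl-2-[(Z)-prop-1-enyl]bicyclo[2.2.2]oct-5-en-2-ol
Product: 12 8β-benzyloxy-1,1-dimethoxy-4β,5β-dimethyl-10βH-decal-6-en-2-one, via potassium carbinolate 10 (not isolated), via potassium C2-enolate 11 (not isolated)
Conditions: KH (1.5 equiv), 18-crown-6 (1.5 equiv), THF, 0 °C to rt; AcOH, −78 °C
Reagents that add atoms: none
Why: Anionic oxy-Cope rearrangement, the reaction type established for 2-alkenylbicyclo[2.2.2]oct-5-en-2-ols from masked o-benzoquinone adducts: the crown-separated potassium alkoxide 10 weakens C2–C7, and a concerted [3,3] shift breaks that bond while propenyl carbon C4 bonds to alkene carbon C5, giving enolate 11 and the C6=C7 alkene. Ring B (C10–C1–C2–C3–C4–C5) closes through this sigmatropic bond in a six-centre boat transition state, the only geometry the cage allows, so the closure is pericyclic and not a polar exo or endo cyclisation; ring A is the cyclohexene released from the cage. C5 is set by the cage, because C4 can reach C5 only on the face that looks at the C1–C2 bridge, the face on which C10 already carries C1, so the fusion is cis with the 5-methyl group and H10 syn. C4 is set by the alkene geometry: in the boat the inward methyl of the (Z)-propenyl group ends on the same side of ring B as the 5-methyl group, whereas an (E)-propenyl group would give the trans-dimethyl epimer, which is why step 3 protects the geometry. The step needs the [3,3] path to outrun retro-addition, [1,3] shift and fragmentation; the syn arrangement of propenyl and alkene, the strain released on opening the bicycle and the delocalised charge of 11 secure this, at the price of a slower shift caused by the inward methyl pressing on the ketal. Protonation of 11 at C3 creates no stereocentre.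

Step 5
Reactants: 12 8β-benzyloxy-1,1-dimethoxy-4β,5β-dimethyl-10βH-decal-6-en-2-one
Product: 13 8β-benzyloxy-4β,5β-dimethyl-10βH-decal-6-en-2-one
Conditions: SmI2 (6 equiv), THF/MeOH (4:1), rt
Reagents that add atoms: none
Why: Reductive cleavage of an α-alkoxy ketone by divalent samarium: ketyl formation, loss of methoxide and protonation of the samarium enolate, run twice, leave C1 as a methylene group. The isolated alkene and the benzyl ether are inert, and no stereocentre is α to the ketone.

Step 6
Reactants: 13 8β-benzyloxy-4β,5β-dimethyl-10βH-decal-6-en-2-one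
Product: 14 8β-benzyloxy-2,2-ethylenedioxy-4β,5β-dimethyl-10βH-decal-6-ene
Conditions: HOCH2CH2OH, PPTS (cat.), benzene, reflux, Dean–Stark
Reagents that add atoms: ethylene glycol, OCCO
Why: Acid-catalysed ketalisation of an unhindered cyclohexanone flanked by two methylene groups; the dioxolane shields C2 from the electron-transfer, enolate and hydride steps that follow.

Step 7
Reactants: 14 8β-benzyloxy-2,2-ethylenedioxy-4β,5β-dimethyl-10βH-decal-6-ene
Product: 15 2,2-ethylenedioxy-4β,5β-dimethyl-10βH-decal-6-en-8β-ol
Conditions: lithium 4,4'-di-tert-butylbiphenylide (LiDBB), THF, −78 °C; H2O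
Reagents that add atoms: none
Why: Reductive debenzylation by single-electron transfer: the radical anion centred on the benzyl ring expels the C8 alkoxide. The isolated C6=C7 alkene, which hydrogenolysis would saturate, accepts no electron at −78 °C.

Step 8
Reactants: 15 2,2-ethylenedioxy-4β,5β-dimethyl-10βH-decal-6-en-8β-ol
Product: 16 2,2-ethylenedioxy-4β,5β-dimethyl-10βH-decal-6-en-8-one
Conditions: Dess–Martin periodinane, NaHCO3, CH2Cl2, 0 °C to rt
Reagents that add atoms: none
Why: Dess–Martin oxidation of a secondary allylic alcohol to the enone; the C8 stereocentre inherited from the cycloaddition is erased. Because C5 is quaternary, the enone can enolise only towards C9.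

Step 9
Reactants: 16 2,2-ethylenedioxy-4β,5β-dimethyl-10βH-decal-6-en-8-one
Product: 18 2,2-ethylenedioxy-9β-hydroxy-4β,5β-dimethyl-10βH-decal-6-en-8-one, via potassium 6,8-dienolate 17 (not isolated)
Conditions: KN(SiMe3)2, THF, −78 °C; 2-(phenylsulfonyl)-3-phenyloxaziridine, −78 °C; AcOH
Reagents that add atoms: 2-(phenylsulfonyl)-3-phenyloxaziridine, O=S(=O)(c1ccccc1)N1OC1c1ccccc1
Why: Enolate hydroxylation with an N-sulfonyloxaziridine (Davis oxidation) of the cross-conjugated dienolate, the only enolate this enone can form. Oxygen is expected on the convex β face of C9, syn to H10 and away from ring B, which is folded under the α face of the cis-decalin.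

Step 10
Reactants: 18 2,2-ethylenedioxy-9β-hydroxy-4β,5β-dimethyl-10βH-decal-6-en-8-one
Product: 19 9β-(tert-butyldimethylsilyloxy)-2,2-ethylenedioxy-4β,5β-dimethyl-10βH-decal-6-en-8-one
Conditions: TBSOTf, 2,6-lutidine, CH2Cl2, −78 to 0 °C
Reagents that add atoms: tert-butyldimethylsilyl trifluoromethanesulfonate, CC(C)(C)[Si](C)(C)OS(=O)(=O)C(F)(F)F
Why: Silylation of the secondary α-ketol with a silyl triflate and a hindered base; the bulky ether resists base and hydride, cannot migrate as an acyl group would, and later anchors the ring A chair as an equatorial group.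

Step 11
Reactants: 19 9β-(tert-butyldimethylsilyloxy)-2,2-ethylenedioxy-4β,5β-dimethyl-10βH-decal-6-en-8-one
Product: 20 9β-(tert-butyldimethylsilyloxy)-2,2-ethylenedioxy-7-iodo-4β,5β-dimethyl-10βH-decal-6-en-8-one
Conditions: I2, pyridine, CH2Cl2, 0 °C to rt
Reagents that add atoms: iodine, II
Why: α-Iodination of a cyclic enone by the Baylis–Hillman-type addition–elimination sequence (pyridine adds to C6, the enolate is iodinated at C7, pyridine leaves), which is known to tolerate a quaternary γ-carbon. C9 is untouched because pyridine does not enolise the ketone.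

Step 12
Reactants: 20 9β-(tert-butyldimethylsilyloxy)-2,2-ethylenedioxy-7-iodo-4β,5β-dimethyl-10βH-decal-6-en-8-one
Product: 21 9β-(tert-butyldimethylsilyloxy)-2,2-ethylenedioxy-7-isopropenyl-4β,5β-dimethyl-10βH-decal-6-en-8-one
Conditions: isopropenyl-B(pin), Pd(dppf)Cl2 (5 mol %), K3PO4, THF/H2O, 45 °C
Reagents that add atoms: 2-isopropenyl-4,4,5,5-tetramethyl-1,3,2-dioxaborolane, CC(=C)B1OC(C)(C)C(C)(C)O1
Why: Suzuki–Miyaura coupling of an α-iodoenone with an alkenylboronate forms the C7–C11 bond at the only halogenated carbon; oxidative addition into the sp2 C–I bond is fast, and the mild phosphate base limits epimerisation at C9.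

Step 13
Reactants: 21 9β-(tert-butyldimethylsilyloxy)-2,2-ethylenedioxy-7-isopropenyl-4β,5β-dimethyl-10βH-decal-6-en-8-one
Product: 23 9β-(tert-butyldimethylsilyloxy)-2,2-ethylenedioxy-7β-isopropenyl-4β,5β-dimethyl-10βH-decalin-8-one, via copper C7-C8 dienolate 22 (not isolated)
Conditions: [(Ph3P)CuH]6 (0.4 equiv), H2O (5 equiv), toluene, rt
Reagents that add atoms: none
Why: Conjugate reduction of the enone by the phosphine-stabilised copper hydride: hydride goes to C6 only, since the isopropenyl alkene is not conjugated with the carbonyl, and dienolate 22 is protonated kinetically at its α-carbon C7, which keeps the C11=C12 bond out of conjugation. In the chair that holds the 9β-silyloxy group equatorial the proton enters C7 axially from the α face, so the isopropenyl group becomes equatorial and β, cis to the 5-methyl group; this is also the more stable epimer.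

Step 14
Reactants: 23 9β-(tert-butyldimethylsilyloxy)-2,2-ethylenedioxy-7β-isopropenyl-4β,5β-dimethyl-10βH-decalin-8-one
Product: 24 9β-(tert-butyldimethylsilyloxy)-2,2-ethylenedioxy-7β-isopropenyl-4β,5β-dimethyl-10βH-decalin-8α-ol
Conditions: NaBH4, CeCl3·7H2O, MeOH, −40 °C
Reagents that add atoms: none
Why: Hydride reduction of a cyclohexanone flanked by two equatorial groups: the small hydride attacks C8 axially from the β face, past only the axial hydrogens on C6 and C10, and gives the equatorial 8α alcohol, trans to both neighbours. The cerium salt buffers the medium so that the β,γ-unsaturated ketone is reduced before it can epimerise or conjugate.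

Step 15
Reactants: 24 9β-(tert-butyldimethylsilyloxy)-2,2-ethylenedioxy-7β-isopropenyl-4β,5β-dimethyl-10βH-decalin-8α-ol
Product: 25 8α-acetoxy-9β-(tert-butyldimethylsilyloxy)-2,2-ethylenedioxy-7β-isopropenyl-4β,5β-dimethyl-10βH-decalin
Conditions: Ac2O, pyridine, DMAP (cat.), CH2Cl2, rt
Reagents that add atoms: acetic anhydride, CC(=O)OC(C)=O
Why: DMAP-catalysed acetylation of the equatorial secondary alcohol installs the C8 acetate of the target while O9 is still silylated, so the two oxygens are differentiated without a selective step.

Step 16
Reactants: 25 8α-acetoxy-9β-(tert-butyldimethylsilyloxy)-2,2-ethylenedioxy-7β-isopropenyl-4β,5β-dimethyl-10βH-decalin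
Product: 26 8α-acetoxy-2,2-ethylenedioxy-7β-isopropenyl-4β,5β-dimethyl-10βH-decalin-9β-ol
Conditions: HF·pyridine, pyridine, THF, 0 °C to rt
Reagents that add atoms: none
Why: Fluoride-induced desilylation under buffered, weakly acidic conditions; no alkoxide is formed, so the acetate stays on O8, and the dioxolane and the alkene are not affected.

Step 17
Reactants: 26 8α-acetoxy-2,2-ethylenedioxy-7β-isopropenyl-4β,5β-dimethyl-10βH-decalin-9β-ol
Product: 27 8α-acetoxy-2,2-ethylenedioxy-7β-isopropenyl-4β,5β-dimethyl-10βH-decalin-9-one
Conditions: Dess–Martin periodinane, NaHCO3, CH2Cl2, rt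
Reagents that add atoms: none
Why: Dess–Martin oxidation under buffered, non-enolising conditions removes the placeholder configuration at C9 without epimerising C8 or the ring-fusion carbon C10, both of which are now α to a ketone.

Step 18
Reactants: 27 8α-acetoxy-2,2-ethylenedioxy-7β-isopropenyl-4β,5β-dimethyl-10βH-decalin-9-one
Product: 28 8α-acetoxy-2,2-ethylenedioxy-7β-isopropenyl-4β,5β-dimethyl-10βH-decalin-9α-ol
Conditions: LiBH(s-Bu)3, THF, −78 °C; AcOH, −78 °C
Reagents that add atoms: none
Why: Reduction with a bulky trialkylborohydride, which attacks cyclohexanones equatorially: the axial α trajectory at C9 is blocked by the syn-axial C5–C4 bond, so hydride enters from the β face and gives the axial 9α alcohol, cis to the C8 acetate. The cold acidic quench protonates the alkoxide before the acetyl group can migrate.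

Step 19
Reactants: 28 8α-acetoxy-2,2-ethylenedioxy-7β-isopropenyl-4β,5β-dimethyl-10βH-decalin-9α-ol
Product: 29 8α-acetoxy-2,2-ethylenedioxy-7β-isopropenyl-4β,5β-dimethyl-9α-[(E)-2-methylbut-2-enoyloxy]-10βH-decalin
Conditions: tigloyl chloride (5 equiv), DMAP (1 equiv), pyridine, CH2Cl2, 0 to 40 °C
Reagents that add atoms: (E)-2-methylbut-2-enoyl chloride, ClC(=O)/C(C)=C/C
Why: Acylation of a hindered axial alcohol by an acid chloride under nucleophilic catalysis; the E enoate is the stable geometric isomer and does not isomerise under these conditions.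

Step 20
Reactants: 29 8α-acetoxy-2,2-ethylenedioxy-7β-isopropenyl-4β,5β-dimethyl-9α-[(E)-2-methylbut-2-enoyloxy]-10βH-decalin
Product: 30 (4S,5R,7R,8R,9S,10S)-8-acetoxy-2-oxoeremophil-11-en-9-yl (E)-2-methylbut-2-enoate
Conditions: PPTS, acetone/H2O (10:1), 50 °C
Reagents that add atoms: water, O
Why: Mild acid hydrolysis of the dioxolane frees the C2 ketone; the two esters and the isopropenyl group tolerate pyridinium tosylate, and no stereocentre is α to the new ketone.

## Compound list

1 | 2-methoxy-4-methylphenol | COc1cc(C)ccc1O | starting material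
2 | benzyl vinyl ether | C=COCc1ccccc1 | starting material
3 | 6,6-dimethoxy-4-methylcyclohexa-2,4-dien-1-one | COC1(OC)C=C(C)C=CC1=O | intermediate (not isolated)
4 | rac-7-endo-benzyloxy-3,3-dimethoxy-5-methylbicyclo[2.2.2]oct-5-en-2-one (1:1 mixture of both enantiomers) | [C@@H]12C=C(C)[C@@H](C[C@H]1OCc1ccccc1)C(OC)(OC)C2=O.[C@H]12C=C(C)[C@H](C[C@@H]1OCc1ccccc1)C(OC)(OC)C2=O | intermediate
5 | (1R,4R,7R)-7-benzyloxy-3,3-dimethoxy-5-methylbicyclo[2.2.2]oct-5-en-2-one (benzyloxy syn to the alkene) | [C@@H]12C=C(C)[C@@H](C[C@H]1OCc1ccccc1)C(OC)(OC)C2=O | intermediate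
6 | (Z)-1-bromoprop-1-ene | C/C=C\Br | starting material
7 | (Z)-prop-1-enyllithium | C/C=C\[Li] | intermediate (not isolated)
8 | (Z)-prop-1-enylmagnesium bromide | C/C=C\[Mg]Br | intermediate (not isolated)
9 | (1R,2S,4R,7R)-7-benzyloxy-3,3-dimethoxy-5-methyl-2-[(Z)-prop-1-enyl]bicyclo[2.2.2]oct-5-en-2-ol (propenyl syn to the alkene) | [C@@H]12C=C(C)[C@@H](C[C@H]1OCc1ccccc1)C(OC)(OC)[C@]2(O)/C=C\C | intermediate
10 | potassium alkoxide of 9 | [C@@H]12C=C(C)[C@@H](C[C@H]1OCc1ccccc1)C(OC)(OC)[C@]2([O-])/C=C\C.[K+] | intermediate (not isolated)
11 | potassium C2(C3)-enolate of 12 | C1=C[C@@]2(C)[C@H](C(OC)(OC)C([O-])=C[C@@H]2C)C[C@H]1OCc1ccccc1.[K+] | intermediate (not isolated)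
12 | 8β-benzyloxy-1,1-dimethoxy-4β,5β-dimethyl-10βH-decal-6-en-2-one | C1=C[C@@]2(C)[C@H](C(OC)(OC)C(=O)C[C@@H]2C)C[C@H]1OCc1ccccc1 | intermediate
13 | 8β-benzyloxy-4β,5β-dimethyl-10βH-decal-6-en-2-one | C1=C[C@@]2(C)[C@H](CC(=O)C[C@@H]2C)C[C@H]1OCc1ccccc1 | intermediate
14 | 8β-benzyloxy-2,2-ethylenedioxy-4β,5β-dimethyl-10βH-decal-6-ene | C1=C[C@@]2(C)[C@H](CC3(OCCO3)C[C@@H]2C)C[C@H]1OCc1ccccc1 | intermediate
15 | 2,2-ethylenedioxy-4β,5β-dimethyl-10βH-decal-6-en-8β-ol | C1=C[C@@]2(C)[C@H](CC3(OCCO3)C[C@@H]2C)C[C@H]1O | intermediate
16 | 2,2-ethylenedioxy-4β,5β-dimethyl-10βH-decal-6-en-8-one | C1=C[C@@]2(C)[C@H](CC3(OCCO3)C[C@@H]2C)CC1=O | intermediate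
17 | potassium 6,8-dienolate of 16 | C1=C[C@@]2(C)[C@H](CC3(OCCO3)C[C@@H]2C)C=C1[O-].[K+] | intermediate (not isolated)
18 | 2,2-ethylenedioxy-9β-hydroxy-4β,5β-dimethyl-10βH-decal-6-en-8-one | C1=C[C@@]2(C)[C@H](CC3(OCCO3)C[C@@H]2C)[C@@H](O)C1=O | intermediate
19 | 9β-(tert-butyldimethylsilyloxy)-2,2-ethylenedioxy-4β,5β-dimethyl-10βH-decal-6-en-8-one | C1=C[C@@]2(C)[C@H](CC3(OCCO3)C[C@@H]2C)[C@@H](O[Si](C)(C)C(C)(C)C)C1=O | intermediate
20 | 9β-(tert-butyldimethylsilyloxy)-2,2-ethylenedioxy-7-iodo-4β,5β-dimethyl-10βH-decal-6-en-8-one | IC1=C[C@@]2(C)[C@H](CC3(OCCO3)C[C@@H]2C)[C@@H](O[Si](C)(C)C(C)(C)C)C1=O | intermediate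
21 | 9β-(tert-butyldimethylsilyloxy)-2,2-ethylenedioxy-7-isopropenyl-4β,5β-dimethyl-10βH-decal-6-en-8-one | C=C(C)C1=C[C@@]2(C)[C@H](CC3(OCCO3)C[C@@H]2C)[C@@H](O[Si](C)(C)C(C)(C)C)C1=O | intermediate
22 | copper C7=C8 dienolate from 21 (phosphine ligand not drawn) | C=C(C)C1C[C@@]2(C)[C@H](CC3(OCCO3)C[C@@H]2C)[C@@H](O[Si](C)(C)C(C)(C)C)C=1O[Cu] | intermediate (not isolated)
23 | 9β-(tert-butyldimethylsilyloxy)-2,2-ethylenedioxy-7β-isopropenyl-4β,5β-dimethyl-10βH-decalin-8-one | C=C(C)[C@H]1C[C@@]2(C)[C@H](CC3(OCCO3)C[C@@H]2C)[C@@H](O[Si](C)(C)C(C)(C)C)C1=O | intermediate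
24 | 9β-(tert-butyldimethylsilyloxy)-2,2-ethylenedioxy-7β-isopropenyl-4β,5β-dimethyl-10βH-decalin-8α-ol | C=C(C)[C@H]1C[C@@]2(C)[C@H](CC3(OCCO3)C[C@@H]2C)[C@@H](O[Si](C)(C)C(C)(C)C)[C@@H]1O | intermediate
25 | 8α-acetoxy-9β-(tert-butyldimethylsilyloxy)-2,2-ethylenedioxy-7β-isopropenyl-4β,5β-dimethyl-10βH-decalin | C=C(C)[C@H]1C[C@@]2(C)[C@H](CC3(OCCO3)C[C@@H]2C)[C@@H](O[Si](C)(C)C(C)(C)C)[C@@H]1OC(C)=O | intermediate
26 | 8α-acetoxy-2,2-ethylenedioxy-7β-isopropenyl-4β,5β-dimethyl-10βH-decalin-9β-ol | C=C(C)[C@H]1C[C@@]2(C)[C@H](CC3(OCCO3)C[C@@H]2C)[C@@H](O)[C@@H]1OC(C)=O | intermediate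
27 | 8α-acetoxy-2,2-ethylenedioxy-7β-isopropenyl-4β,5β-dimethyl-10βH-decalin-9-one | C=C(C)[C@H]1C[C@@]2(C)[C@H](CC3(OCCO3)C[C@@H]2C)C(=O)[C@@H]1OC(C)=O | intermediate
28 | 8α-acetoxy-2,2-ethylenedioxy-7β-isopropenyl-4β,5β-dimethyl-10βH-decalin-9α-ol | C=C(C)[C@H]1C[C@@]2(C)[C@H](CC3(OCCO3)C[C@@H]2C)[C@H](O)[C@@H]1OC(C)=O | intermediate
29 | 8α-acetoxy-2,2-ethylenedioxy-7β-isopropenyl-4β,5β-dimethyl-9α-[(E)-2-methylbut-2-enoyloxy]-10βH-decalin | C=C(C)[C@H]1C[C@@]2(C)[C@H](CC3(OCCO3)C[C@@H]2C)[C@H](OC(=O)/C(C)=C/C)[C@@H]1OC(C)=O | intermediate
30 | (4S,5R,7R,8R,9S,10S)-8-acetoxy-2-oxoeremophil-11-en-9-yl (E)-2-methylbut-2-enoate | C=C(C)[C@H]1C[C@@]2(C)[C@H](CC(=O)C[C@@H]2C)[C@H](OC(=O)/C(C)=C/C)[C@@H]1OC(C)=O | target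

## Step count and least certain steps

Total step count: 20. Longest linear sequence: 20 steps, from 1 to 30; bromide 6 enters at step 3.

**Step 4 (key step).**
- What may go wrong: the inward methyl group of the Z-propenyl unit is pressed against the C1 ketal and H10 in the boat, so the [3,3] shift slows. The alkoxide can then fragment by loss of the propenyl anion back towards 5, or rearrange by a [1,3] shift.
- Fallback: the neutral siloxy-Cope variant. From 9, silylation with N-trimethylsilylimidazole gives the trimethylsilyl ether of 9, F1, which has no alkoxide to fragment. Heating in a sealed tube (o-dichlorobenzene, about 220 °C) should drive the same shift through the same boat to the trimethylsilyl enol ether of 12, F2. Buffered fluoride (TBAF, AcOH) then returns the route to 12.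

**Step 13.**
- What may go wrong: protonation of the dienolate at its γ-carbon, or base-induced migration of the C11=C12 bond into conjugation with the C8 ketone; slow hydride transfer to the hindered C6, allowing 1,2-reduction; protonation of C7 from the β face.
- Fallback: convergence through the conjugated isomer. The crude reduction product from 21 is isomerised completely with DBU to the 7-isopropylidene ketone F4, which has no C7 stereocentre. Its thermodynamic potassium dienolate (KOt-Bu, t-BuOH/THF) is quenched inversely into cold aqueous acetic acid. This deconjugative α-protonation rejoins the route at 23 under conditions chosen for the protonation alone.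

**Step 9.**
- What may go wrong: incomplete facial selectivity of oxygen transfer to C9, and loss of dienolate by addition to the sulfonylimine that the oxidant releases.
- Fallback: Rubottom oxidation. From 16, TBSOTf and Et3N give the silyl dienol ether F3. Epoxidation of its electron-rich C8=C9 bond with mCPBA (NaHCO3, hexane/CH2Cl2, −20 °C) and 1,4-silyl shift should give 19 directly, without 18 and without an imine in the flask. Any 9α epimer that is carried on is corrected at 27, at the price of a less firmly anchored chair in step 13.

**Step 18.**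
- What may go wrong: migration of the acetyl group to the new C9 alkoxide before the quench, partial reductive loss of the acetate, or competing axial attack.
- Fallback: give up the acetate during the reduction. From 27, reduction with excess LiBH(s-Bu)3 followed by K2CO3 in MeOH gives the 8α,9α-diol F5 wherever the acetyl group has moved. Its dibutylstannylene acetal (Bu2SnO, toluene, reflux) is then acetylated with AcCl at the equatorial O8, which rejoins the route at 28.

**Step 19.**
- What may go wrong: acylation of the hindered axial O9 is slow, so base-mediated acetyl migration from O8 to O9 and tigloylation of the freed equatorial O8 would give the regioisomeric diester.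
- Fallback: reverse the order of the two acylations. From 28, methanolysis (K2CO3, MeOH) gives the 8α,9α-diol F5. TESCl and imidazole silylate the equatorial O8 to the 8α-triethylsilyl ether F6. Forcing tigloylation of O9 (tigloyl chloride, DMAP, 60 °C), now without a neighbouring acyl group, gives the 9α-tiglate silyl ether F7. HF·pyridine frees O8 to the 9α-tiglate 8α-alcohol F8. Rapid acetylation of this unhindered alcohol (Ac2O, pyridine) rejoins the route at 29.

## Further compounds

F1 | step 4 | trimethylsilyl ether of 9 | [C@@H]12C=C(C)[C@@H](C[C@H]1OCc1ccccc1)C(OC)(OC)[C@]2(O[Si](C)(C)C)/C=C\C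
F2 | step 4 | 8β-benzyloxy-1,1-dimethoxy-4β,5β-dimethyl-2-trimethylsilyloxy-10βH-decala-2,6-diene | C1=C[C@@]2(C)[C@H](C(OC)(OC)C(O[Si](C)(C)C)=C[C@@H]2C)C[C@H]1OCc1ccccc1
F3 | step 9 | 8-(tert-butyldimethylsilyloxy)-2,2-ethylenedioxy-4β,5β-dimethyl-10βH-decala-6,8-diene | C1=C[C@@]2(C)[C@H](CC3(OCCO3)C[C@@H]2C)C=C1O[Si](C)(C)C(C)(C)C
F4 | step 13 | 9β-(tert-butyldimethylsilyloxy)-2,2-ethylenedioxy-7-isopropylidene-4β,5β-dimethyl-10βH-decalin-8-one | CC(C)=C1C[C@@]2(C)[C@H](CC3(OCCO3)C[C@@H]2C)[C@@H](O[Si](C)(C)C(C)(C)C)C1=O
F5 | step 18 | 2,2-ethylenedioxy-7β-isopropenyl-4β,5β-dimethyl-10βH-decalin-8α,9α-diol | C=C(C)[C@H]1C[C@@]2(C)[C@H](CC3(OCCO3)C[C@@H]2C)[C@H](O)[C@@H]1O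
F6 | step 19 | 2,2-ethylenedioxy-7β-isopropenyl-4β,5β-dimethyl-8α-triethylsilyloxy-10βH-decalin-9α-ol | C=C(C)[C@H]1C[C@@]2(C)[C@H](CC3(OCCO3)C[C@@H]2C)[C@H](O)[C@@H]1O[Si](CC)(CC)CC
F7 | step 19 | 2,2-ethylenedioxy-7β-isopropenyl-4β,5β-dimethyl-9α-[(E)-2-methylbut-2-enoyloxy]-8α-triethylsilyloxy-10βH-decalin | C=C(C)[C@H]1C[C@@]2(C)[C@H](CC3(OCCO3)C[C@@H]2C)[C@H](OC(=O)/C(C)=C/C)[C@@H]1O[Si](CC)(CC)CC
F8 | step 19 | 2,2-ethylenedioxy-7β-isopropenyl-4β,5β-dimethyl-9α-[(E)-2-methylbut-2-enoyloxy]-10βH-decalin-8α-ol | C=C(C)[C@H]1C[C@@]2(C)[C@H](CC3(OCCO3)C[C@@H]2C)[C@H](OC(=O)/C(C)=C/C)[C@@H]1O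
A1 | alternative 1 | 9β-(tert-butyldimethylsilyloxy)-2,2-ethylenedioxy-7β-isopropenyl-4β,5β-dimethyl-10βH-decalin-8α-ol (same structure as 24) | C=C(C)[C@H]1C[C@@]2(C)[C@H](CC3(OCCO3)C[C@@H]2C)[C@@H](O[Si](C)(C)C(C)(C)C)[C@@H]1O
A2 | alternative 1 | 7,8-seco aldehyde of A1: ring B cyclohexane (C2 dioxolane, 4β-methyl) with methyl and 3-methylbut-2-enyl on C5 and CH(OTBS)CHO on C10 | CC(C)=CC[C@@]1(C)[C@H](CC2(OCCO2)C[C@@H]1C)[C@@H](O[Si](C)(C)C(C)(C)C)C=O
A3 | alternative 2 | 2-(tert-butyldimethylsilyloxy)-7β-isopropenyl-8α,9α-isopropylidenedioxy-4β,5β-dimethyl-10βH-decal-1-en-6-one | C=C(C)[C@H]1C(=O)[C@@]2(C)[C@H](C=C(O[Si](C)(C)C(C)(C)C)C[C@@H]2C)[C@@H]3OC(C)(C)O[C@H]13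
A4 | alternative 2 | open-chain trienone: (E)-tiglyl ketone, C7 isopropenyl, C8/C9 acetonide, (E)-2-silyloxybuta-1,3-dienyl on C9 | C=C(C)[C@@H](C(=O)/C(C)=C/C)[C@H]1OC(C)(C)O[C@H]1/C=C/C(=C)O[Si](C)(C)C(C)(C)C
A5 | alternative 3 | 4β,5β-dimethyl-10βH-decal-6-ene-2,8-dione | C1=C[C@@]2(C)[C@H](CC(=O)C[C@@H]2C)CC1=O
A6 | alternative 3 | 4-methyl-4-[(S)-4-oxopentan-2-yl]cyclohexa-2,5-dien-1-one | CC(=O)C[C@H](C)C1(C)C=CC(=O)C=C1
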